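# Proposed synthesis of 3-hydroxyglabrol (29)

## Analysis of the target

3-Hydroxyglabrol (29) is a dihydroflavonol. Ring A (a resorcinol-type benzene) is fused to the dihydropyranone ring C, which carries ring B at C2, a hydroxyl at C3 and the ketone at C4. Ring A bears a free 7-OH and a prenyl group at C8; ring B bears a free 4'-OH and a prenyl group at C3'. The only stereocentres are the neighbours C2 and C3, (2R,3R), with the aryl group and the hydroxyl trans and both equatorial on the half-chair of ring C. Both centres are labile in the final oxidation state: C3 is alpha to the ketone, and its enolate can expel the O1 phenoxide from C2 and open ring C. Base must therefore be kept away from the finished ketol. The two prenyl groups are trisubstituted alkenes ortho to phenols. They close to chromans under strong acid, react with peracids, dioxiranes and hydrogenation catalysts, and their ArCH2 positions are open to hydride-abstracting benzylic oxidants. The difficulty is to set two contiguous stereocentres absolutely while bringing oxygen to C3 and C4 without any reagent that must tell a ring C alkene or C–H bond from the prenyl groups. The route rests on one feature of ring C: the bonds O1–C2 and C3–C4 enclose the C2–C3 unit, which carries ring B on C2 and oxygen on C3 and can enter as an alkene of the correct oxidation level. The remaining four atoms O1–C8a–C4a–C4 are then the ortho-quinone methide of a ring A salicylaldehyde, whose C4 can carry an alkoxy group as a masked ketone.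

## Retrosynthetic reasoning

**29 from 28.** The last operation is removal of all silicon from 28: the two aryl silyl ethers and the silyl ether on O3. One buffered fluoride treatment does this, so the free ketol never meets base and the prenyl phenols never meet strong acid.

**28 from 27 from 26.** The C4 carbonyl is traced to the C4 alcohol 27 and this to the C4 methyl ether 26. C4 is benzylic and has O1 ortho and the C7 oxygen para, so its methoxy group is an ortho-quinone methide precursor and exchanges with water under mild acid. Because the C4 oxygen is already in place, no C–H oxidation next to the prenyl groups is needed; the forward steps are a solvolysis and a neutral alcohol oxidation.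

**26 from 24 from 23.** The silyl group on O3 is exchanged for the acetyl group of 23. An acetate on O3 would bridge to the C4 cation during the solvolysis, and the bridged ion would pass the acyl group to O4 or lose it, so the two oxygens would no longer be distinguished. It would also have to be removed by base from the finished ketol. The exchange is therefore made at the flavan stage, where C2 and C3 cannot epimerise.

**23 from 12, 20 and 21 (key disconnection).** Cutting O1–C2 and C3–C4 divides the molecule into two halves of equal size, each with one aromatic ring and one prenyl group. The ring A half is salicylaldehyde 12, activated by orthoformate 21 through acetal 22; the ring B half is the (E)-enol acetate 20. No other pair of cuts in ring C forms both stereocentres in the ring-forming event and delivers C3 and C4 at their final oxidation levels. The forward reaction has to join C3 (not C2) to C4, keep the alkene geometry as the 2,3-trans relationship, and select one face.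

**12 from 10, 9, 6, 3 and 1.** The C–CHO and C–prenyl bonds of ring A are cut in turn. Both are made by directed metalation of the bis-acetal 3 of resorcinol (1): first between the two oxygens (aryllithium 5, trapped by 4 to give 6), then ortho to one of them (aryllithium 8, trapped by 7 to give 9). This fixes the 1,2,3,4-substitution pattern without any regiochemical ambiguity. Acetal removal to 10 and silylation of the non-chelated phenol with 11 give 12.

**20 from 18, 15, 14 and 13.** The enol C–O bond is cut to alkenylboronate 18 and copper acetate 19, a coupling that keeps the alkene geometry. The C=C bond of 18 is cut to aldehyde 15 and the gem-diboryl reagent 16 (through its lithio derivative 17), an olefination that gives the trans isomer. Aldehyde 15 comes from 13 by ortho C-prenylation with 4 (to 14) and silylation with 11.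

## Alternatives that were turned down

**Alternative 1:** Ring A itself is disconnected (C4a–C5) together with O1–C2. In the forward direction, mild base would fold the open-chain epoxy tetracarbonyl compound A2. An aldol condensation of C4a onto the C5 aldehyde followed by enolisation would make ring A, and the new C8a phenoxide would then open the epoxide at C2 to give the mono-silylated target A1. In its favour, two rings form in one operation, the stereocentres come from an epoxide that a known asymmetric epoxidation can supply, and A1 is one desilylation from the target. On the origin of absolute configuration it is stronger than the chosen route. Against it: A2 is a chain of 1,3-dicarbonyl units with a free aldehyde and several competing aldol and Claisen folding modes. Its epoxy ketone is acidic at C3 and can open or rearrange under the very base that must trigger the fold. The phenoxide may attack C3 (five-membered ring) instead of C2. Building ring A from a chain also gains nothing when resorcinol already contains it, and the assembly of A2 would take more steps than both halves of the chosen route together. The chosen strategy offers two stable aromatic precursors and places the risk in one bond-forming step instead of in the handling of a polycarbonyl chain.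

**Alternative 2:** The bonds C4a–C4, C4–C3 and O1–C2 are cut, so that ortho-iodophenol A4, a one-carbon carbonyl unit and arylacetylene A5 are combined. PdCl2(PPh3)2 in diethylamine would effect a carbonylative alkyne coupling and the cyclisation of the resulting ynone to flavone A3. In its favour, this is established, convergent chemistry that tolerates prenyl groups and acetal protecting groups, and A5 derives from the same aldehyde used here. As a ring-forming step it is more reliable than the chosen key step. Against it: A3 is flat, so both stereocentres must be made afterwards in separate operations. The first is an enantioselective conjugate reduction of a 2-arylchromone; this substrate class is sluggish, and hydrogenation catalysts cannot be used beside two prenyl groups. The second is a C3 hydroxylation through an enolate or enol ether, which needs an electrophilic oxidant that must ignore two electron-rich alkenes, and the enolate can open ring C and racemise C2. The acetals would finally be removed with acid beside free ortho-prenyl phenols. At least three further steps with selectivity problems follow the key step. The chosen strategy forms the ring with both centres and with C3 and C4 already oxygenated.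

**Alternative 3:** Only C3=C4 is cut. The precursor A7 is the aryl ether of an enantioenriched allylic alcohol, so C2 is already set, and it carries the silyl enol ether of an ortho-acetyl group. The second-generation Grubbs catalyst RuCl2(=CHPh)(PCy3)(H2IMes) would close ring C to the 4-silyloxy-2H-chromene A6 with extrusion of the two terminal CH2 groups. In its favour, C2 comes from proven asymmetric chemistry and passes through a neutral step, and A6 is an enol ether ready for oxidation at C3 under the control of the C2 aryl group. On the security of the C2 configuration it is stronger than the chosen route. Against it: the C8 prenyl group sits next to O1 and can close a seven-membered ring with the vinyl group, in competition with the hindered 1,1-disubstituted enol ether. The subsequent C3 oxidation needs a peracid or dioxirane in the presence of two prenyl alkenes. Making A7 requires etherification of a hindered phenol with a doubly activated secondary alcohol, which is prone to ionisation and loss of configuration, and acid deprotection again comes last. The sequence is longer and linear. The chosen strategy uses no alkene-selective reagent after the prenyl groups are in place and sets C2 and C3 together.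

Key step: step 10

Assumption: one enantiomer of the phosphoric acid is taken to give the (2R,3S) cycloadduct 23; the sense of induction is not assigned in advance.

Remark: C3 is S in 23, 24, 26 and 27 and R in 28 and 29 only because the CIP ranking of C4 against C2 changes when C4 becomes a carbonyl; the spatial arrangement is the same throughout.

## Route

Step 1
Reactants: 1 resorcinol; 2 chloromethyl methyl ether
Product: 3 1,3-bis(methoxymethoxy)benzene
Conditions: NaH, DMF, 0 °C to rt
Reagents that add atoms: chloromethyl methyl ether, COCCl
Why: Double Williamson O-alkylation of the bis-phenoxide; the two acetal ethers are installed as directing groups for the two metalations that follow.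

Step 2
Reactants: 3 1,3-bis(methoxymethoxy)benzene; 4 prenyl bromide
Product: 6 1,3-bis(methoxymethoxy)-2-(3-methylbut-2-en-1-yl)benzene, via aryllithium 5 (not isolated)
Conditions: n-BuLi, THF, 0 °C to rt; then CuI (10 mol %), 4, −78 °C to rt
Reagents that add atoms: prenyl bromide, CC(C)=CCBr
Why: Directed ortho-metalation takes place at C2, between the two coordinating ethers; copper-catalysed allylic substitution at the primary carbon of 4 then gives the linear prenyl group.

Step 3
Reactants: 6 1,3-bis(methoxymethoxy)-2-prenylbenzene; 7 N,N-dimethylformamide
Product: 9 2,4-bis(methoxymethoxy)-3-prenylbenzaldehyde, via aryllithium 8 (not isolated)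
Conditions: s-BuLi, TMEDA, THF, −78 °C; then 7, −78 °C to rt; H2O
Reagents that add atoms: N,N-dimethylformamide, CN(C)C=O
Why: Second directed ortho-metalation; the only ring positions ortho to an acetal ether are the equivalent C4 and C6, and formylation of the aryllithium with 7 gives a single aldehyde. The low temperature and the chelating diamine favour the ether-directed ring lithiation over deprotonation of the prenyl CH2.

Step 4
Reactants: 9 2,4-bis(methoxymethoxy)-3-prenylbenzaldehyde
Product: 10 2,4-dihydroxy-3-prenylbenzaldehyde
Conditions: conc. HCl (cat.), MeOH, rt to 40 °C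
Reagents that add atoms: none
Why: Acid-catalysed acetal exchange of both methoxymethyl ethers with the solvent; dilute acid and low temperature are chosen because they should not add the freed phenols across the prenyl alkene.

Step 5
Reactants: 10 2,4-dihydroxy-3-prenylbenzaldehyde; 11 chlorotriisopropylsilane
Product: 12 2-hydroxy-3-prenyl-4-(triisopropylsilyloxy)benzaldehyde
Conditions: 11 (1.05 equiv), imidazole, CH2Cl2, 0 °C
Reagents that add atoms: chlorotriisopropylsilane, CC(C)[Si](Cl)(C(C)C)C(C)C
Why: Phenol silylation; the 2-OH is hydrogen-bonded to the aldehyde and flanked on both sides, so only the 4-OH should react.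

Step 6
Reactants: 13 4-hydroxybenzaldehyde; 4 prenyl bromide
Product: 14 4-hydroxy-3-prenylbenzaldehyde
Conditions: KOH, H2O, rt
Reagents that add atoms: prenyl bromide, CC(C)=CCBr
Why: Ortho C-alkylation of the phenoxide in water, where solvation of oxygen favours carbon attack; the two ortho positions are equivalent, so one regioisomer results. Modest conversion is expected and unreacted 13 is recovered.

Step 7
Reactants: 14 4-hydroxy-3-prenylbenzaldehyde; 11 chlorotriisopropylsilane
Product: 15 3-prenyl-4-(triisopropylsilyloxy)benzaldehyde
Conditions: 11, imidazole, DMF, rt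
Reagents that add atoms: chlorotriisopropylsilane, CC(C)[Si](Cl)(C(C)C)C(C)C
Why: Standard phenol silylation; the bulky silyl ether survives the organolithium, copper and acid steps ahead and leaves with fluoride at the end.

Step 8
Reactants: 15 3-prenyl-4-(triisopropylsilyloxy)benzaldehyde; 16 bis(4,4,5,5-tetramethyl-1,3,2-dioxaborolan-2-yl)methane
Product: 18 (E)-2-{2-[3-prenyl-4-(triisopropylsilyloxy)phenyl]ethenyl}-4,4,5,5-tetramethyl-1,3,2-dioxaborolane, via lithiated bis(boronate) 17 (not isolated)
Conditions: 16, lithium 2,2,6,6-tetramethylpiperidide (from the amine and n-BuLi), THF, 0 °C; then 15, −78 °C to rt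
Reagents that add atoms: bis(4,4,5,5-tetramethyl-1,3,2-dioxaborolan-2-yl)methane, CC1(C)OB(CB2OC(C)(C)C(C)(C)O2)OC1(C)C
Why: Boron–Wittig olefination: the alpha-boryl carbanion adds to the aldehyde and syn elimination of a boron–oxygen unit gives the trans alkenylboronate in one step from the aldehyde.

Step 9
Reactants: 18 (E)-alkenylboronate; 19 copper diacetate Cu(OAc)2
Product: 20 (E)-2-[3-prenyl-4-(triisopropylsilyloxy)phenyl]ethenyl acetate
Conditions: Cu(OAc)2 (2.2 equiv), Et3N, 4 Å MS, MeCN, dry air, rt
Reagents that add atoms: copper diacetate Cu(OAc)2, CC(=O)[O-].CC(=O)[O-].[Cu+2]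
Why: Chan–Lam-type oxidative C–O coupling: boron-to-copper transmetalation and reductive elimination from a trivalent alkenylcopper acetate transfer acetate to carbon with retention of the (E) geometry.

Step 10
Reactants: 12 2-hydroxy-3-prenyl-4-(triisopropylsilyloxy)benzaldehyde; 21 trimethyl orthoformate; 20 (E)-enol acetate
Product: 23 (2R,3S,4RS)-4-methoxy-8-prenyl-2-[3-prenyl-4-(triisopropylsilyloxy)phenyl]-7-(triisopropylsilyloxy)chroman-3-yl acetate, via dimethyl acetal 22 (not isolated)
Conditions: 21 (1.5 equiv), 3,3'-bis(2,4,6-triisopropylphenyl)-1,1'-binaphthyl-2,2'-diyl hydrogen phosphate (10 mol %, with the enantiomer chosen for (2R,3S)-23), 5 Å MS, toluene, rt; then 20 (1.3 equiv), −30 to 0 °C; Et3N quench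
Reagents that add atoms: trimethyl orthoformate, COC(OC)OC
Why: Proposed new method: the acid first converts 12 with 21 into acetal 22 and then ionises it to an oxocarbenium ion, the O-protonated 4-methoxy ortho-quinone methide, held as an ion pair with the chiral phosphate, which also hydrogen-bonds the phenol. The acetoxy-bearing carbon of 20 adds to the cationic carbon (C3–C4 bond) and the para-silyloxybenzyl cation so formed is captured by the phenol oxygen (O1–C2 bond), an asynchronous inverse-electron-demand hetero-Diels–Alder reaction. Ring C is the only ring formed; it closes as the six-membered ring of a formal [4+2] cycloaddition, the second bond being a 6-exo-trig capture by O1 of the benzylic cation drawn in its para-quinone methide form. C3 is set in the C–C bond formation, where the phosphate counter-ion is asked to shield one face of the ion pair; C2 follows from C3, because suprafacial addition to the (E)-alkene, and in the stepwise limit the diequatorial closure, both place the aryl group trans to the acetate; C4 forms as a mixture and is erased in step 14. The step needs regioselectivity (C3, not C2, bonded to C4), secured because the para-oxygenated ring B stabilises the developing cation far better than the acyloxy group could. It also needs chemoselectivity for the conjugated enol acetate over the prenyl alkenes, which rests on the same conjugation. The closest known reactions are the acid-catalysed three-component synthesis of 4-alkoxychromans from salicylaldehydes, orthoformates and styrenes, and chiral phosphoric acid-catalysed cycloadditions of ortho-quinone methides with electron-rich alkenes; an enol ester as the alkene and control of absolute configuration in this variant have not been shown.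

Step 11
Reactants: 23 cycloadduct acetate
Product: 24 (2R,3S,4RS)-4-methoxy-8-prenyl-2-[3-prenyl-4-(triisopropylsilyloxy)phenyl]-7-(triisopropylsilyloxy)chroman-3-ol
Conditions: K2CO3 (0.2 equiv), MeOH/THF, 0 °C to rt
Reagents that add atoms: none
Why: Base-catalysed transesterification of the secondary acetate, done at the flavan stage where neither C2 nor C3 can epimerise; the aryl silyl ethers are shielded by their ortho prenyl groups and the C4 methyl ether is inert to base.

Step 12
Reactants: 24 3-hydroxy-4-methoxyflavan; 25 tert-butylchlorodimethylsilane
Product: 26 (2R,3S,4RS)-3-(tert-butyldimethylsilyloxy)-4-methoxy-8-prenyl-2-[3-prenyl-4-(triisopropylsilyloxy)phenyl]-7-(triisopropylsilyloxy)chroman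
Conditions: 25, imidazole, DMAP (cat.), DMF, 40 °C
Reagents that add atoms: tert-butylchlorodimethylsilane, CC(C)(C)[Si](C)(C)Cl
Why: Silylation of the equatorial secondary alcohol with the chloride rather than a silyl triflate, which could ionise the C4 ether; the silyl ether cannot bridge to C4 and leaves together with the aryl silyl groups at the end.

Step 13
Reactants: 26 3-silyloxy-4-methoxyflavan
Product: 27 (2R,3S,4RS)-3-(tert-butyldimethylsilyloxy)-8-prenyl-2-[3-prenyl-4-(triisopropylsilyloxy)phenyl]-7-(triisopropylsilyloxy)chroman-4-ol
Conditions: PPTS (cat.), MeCN/H2O 9:1, 40 °C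
Reagents that add atoms: water, O
Why: SN1 solvolysis: the C4 ether ionises under weak acid because the cation is stabilised by O1 (ortho) and the C7 oxygen (para), and water captures it. Both C4 epimers pass through the same cation, and the weak acid should leave the silyl ethers and the prenyl groups alone.

Step 14
Reactants: 27 flavan-4-ol
Product: 28 (2R,3R)-3-(tert-butyldimethylsilyloxy)-8-prenyl-2-[3-prenyl-4-(triisopropylsilyloxy)phenyl]-7-(triisopropylsilyloxy)chroman-4-one
Conditions: Dess–Martin periodinane, pyridine, CH2Cl2, 0 °C to rt
Reagents that add atoms: none
Why: Dess–Martin oxidation of the secondary benzylic alcohol; both C4 epimers converge on one ketone, and the buffered neutral conditions should touch neither the prenyl alkenes, the silyl ethers nor the C3 centre.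

Step 15
Reactants: 28 tris-silylated dihydroflavonol
Product: 29 3-hydroxyglabrol, (2R,3R)
Conditions: Bu4NF, AcOH (1:1, 4 equiv), THF, 0 °C to rt
Reagents that add atoms: none
Why: Fluoride-mediated cleavage of the two aryl silyl ethers and of the silyl ether alpha to the ketone; the acetic acid buffer keeps the ketol away from basic fluoride, so ring opening, C3 epimerisation and air oxidation to the flavonol should be avoided.

## Compound list

1 | resorcinol | Oc1cccc(O)c1 | starting material
2 | chloromethyl methyl ether | COCCl | starting material
3 | 1,3-bis(methoxymethoxy)benzene | COCOc1cccc(OCOC)c1 | intermediate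
4 | prenyl bromide (1-bromo-3-methylbut-2-ene) | CC(C)=CCBr | starting material
5 | 2-lithio-1,3-bis(methoxymethoxy)benzene | [Li]c1c(OCOC)cccc1OCOC | intermediate
6 | 1,3-bis(methoxymethoxy)-2-(3-methylbut-2-en-1-yl)benzene | COCOc1cccc(OCOC)c1CC=C(C)C | intermediate
7 | N,N-dimethylformamide | CN(C)C=O | starting material
8 | 4-lithio-1,3-bis(methoxymethoxy)-2-prenylbenzene | [Li]c1ccc(OCOC)c(CC=C(C)C)c1OCOC | intermediate
9 | 2,4-bis(methoxymethoxy)-3-prenylbenzaldehyde | COCOc1ccc(C=O)c(OCOC)c1CC=C(C)C | intermediate
10 | 2,4-dihydroxy-3-prenylbenzaldehyde | O=Cc1ccc(O)c(CC=C(C)C)c1O | intermediate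
11 | chlorotriisopropylsilane | CC(C)[Si](Cl)(C(C)C)C(C)C | starting material
12 | 2-hydroxy-3-prenyl-4-(triisopropylsilyloxy)benzaldehyde | O=Cc1ccc(O[Si](C(C)C)(C(C)C)C(C)C)c(CC=C(C)C)c1O | intermediate
13 | 4-hydroxybenzaldehyde | O=Cc1ccc(O)cc1 | starting material
14 | 4-hydroxy-3-prenylbenzaldehyde | O=Cc1ccc(O)c(CC=C(C)C)c1 | intermediate
15 | 3-prenyl-4-(triisopropylsilyloxy)benzaldehyde | O=Cc1ccc(O[Si](C(C)C)(C(C)C)C(C)C)c(CC=C(C)C)c1 | intermediate
16 | bis(4,4,5,5-tetramethyl-1,3,2-dioxaborolan-2-yl)methane | CC1(C)OB(CB2OC(C)(C)C(C)(C)O2)OC1(C)C | starting material
17 | lithio-bis(4,4,5,5-tetramethyl-1,3,2-dioxaborolan-2-yl)methane | [Li]C(B1OC(C)(C)C(C)(C)O1)B1OC(C)(C)C(C)(C)O1 | intermediate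
18 | (E)-2-{2-[3-prenyl-4-(triisopropylsilyloxy)phenyl]ethenyl}-4,4,5,5-tetramethyl-1,3,2-dioxaborolane | CC(C)=CCc1cc(/C=C/B2OC(C)(C)C(C)(C)O2)ccc1O[Si](C(C)C)(C(C)C)C(C)C | intermediate
19 | copper diacetate Cu(OAc)2 | CC(=O)[O-].CC(=O)[O-].[Cu+2] | starting material
20 | (E)-2-[3-prenyl-4-(triisopropylsilyloxy)phenyl]ethenyl acetate | CC(=O)O/C=C/c1ccc(O[Si](C(C)C)(C(C)C)C(C)C)c(CC=C(C)C)c1 | intermediate
21 | trimethyl orthoformate | COC(OC)OC | starting material
22 | 2-(dimethoxymethyl)-6-prenyl-5-(triisopropylsilyloxy)phenol | COC(OC)c1ccc(O[Si](C(C)C)(C(C)C)C(C)C)c(CC=C(C)C)c1O | intermediate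
23 | (2R,3S,4RS)-4-methoxy-8-prenyl-2-[3-prenyl-4-(triisopropylsilyloxy)phenyl]-7-(triisopropylsilyloxy)chroman-3-yl acetate | CC(C)=CCc1cc([C@H]2Oc3c(CC=C(C)C)c(O[Si](C(C)C)(C(C)C)C(C)C)ccc3C(OC)[C@@H]2OC(C)=O)ccc1O[Si](C(C)C)(C(C)C)C(C)C | intermediate
24 | (2R,3S,4RS)-4-methoxy-8-prenyl-2-[3-prenyl-4-(triisopropylsilyloxy)phenyl]-7-(triisopropylsilyloxy)chroman-3-ol | CC(C)=CCc1cc([C@H]2Oc3c(CC=C(C)C)c(O[Si](C(C)C)(C(C)C)C(C)C)ccc3C(OC)[C@@H]2O)ccc1O[Si](C(C)C)(C(C)C)C(C)C | intermediate
25 | tert-butylchlorodimethylsilane | CC(C)(C)[Si](C)(C)Cl | starting material
26 | (2R,3S,4RS)-3-(tert-butyldimethylsilyloxy)-4-methoxy-8-prenyl-2-[3-prenyl-4-(triisopropylsilyloxy)phenyl]-7-(triisopropylsilyloxy)chroman | CC(C)=CCc1cc([C@H]2Oc3c(CC=C(C)C)c(O[Si](C(C)C)(C(C)C)C(C)C)ccc3C(OC)[C@@H]2O[Si](C)(C)C(C)(C)C)ccc1O[Si](C(C)C)(C(C)C)C(C)C | intermediate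
27 | (2R,3S,4RS)-3-(tert-butyldimethylsilyloxy)-8-prenyl-2-[3-prenyl-4-(triisopropylsilyloxy)phenyl]-7-(triisopropylsilyloxy)chroman-4-ol | CC(C)=CCc1cc([C@H]2Oc3c(CC=C(C)C)c(O[Si](C(C)C)(C(C)C)C(C)C)ccc3C(O)[C@@H]2O[Si](C)(C)C(C)(C)C)ccc1O[Si](C(C)C)(C(C)C)C(C)C | intermediate
28 | (2R,3R)-3-(tert-butyldimethylsilyloxy)-8-prenyl-2-[3-prenyl-4-(triisopropylsilyloxy)phenyl]-7-(triisopropylsilyloxy)chroman-4-one | CC(C)=CCc1cc([C@H]2Oc3c(CC=C(C)C)c(O[Si](C(C)C)(C(C)C)C(C)C)ccc3C(=O)[C@@H]2O[Si](C)(C)C(C)(C)C)ccc1O[Si](C(C)C)(C(C)C)C(C)C | intermediate
29 | 3-hydroxyglabrol, (2R,3R)-3,7-dihydroxy-2-(4-hydroxy-3-prenylphenyl)-8-prenylchroman-4-one | CC(C)=CCc1cc([C@H]2Oc3c(ccc(O)c3CC=C(C)C)C(=O)[C@@H]2O)ccc1O | target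

## Step count and least certain steps

Total step count: 15. Longest linear sequence: 11 steps (steps 1–5 and 10–15, from 1); the ring B branch has 4 steps (6–9) before the union.

**Step 10 (key step).** Three things may go wrong.
- Facial selection may be poor if the acetal ionises only through a loose ion pair or an uncatalysed background path. A more acidic member of the same catalyst family, the corresponding N-triflylphosphoramide (enantiomer as required for 23), is the first adjustment.
- The cation may be captured by a prenyl alkene or by the methanol that is released.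
- The enol acetate may be solvolysed by that methanol; hence the sieves and the low temperature.

The fallback uses known chemistry, sets out from 6 and 14 and re-enters the route at 29. Lithiation of 6 as in step 3 and trapping with N-methoxy-N-methylacetamide gives the methyl ketone 1-[2,4-bis(methoxymethoxy)-3-prenylphenyl]ethanone F1. Aldehyde 14 is protected with 2 and i-Pr2NEt as 4-(methoxymethoxy)-3-prenylbenzaldehyde F2. Claisen–Schmidt condensation (KOH, EtOH) joins them to the (E)-chalcone F3. Juliá–Colonna epoxidation (poly-L-leucine, urea–H2O2, DBU, THF) attacks only the electron-poor enone and gives the (2R,3S)-epoxy ketone F4. HCl in methanol then removes the three acetal groups, and the freed 2'-phenol opens the epoxide at the benzylic carbon with inversion to give 29 directly.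

**Step 9.** Protodeboronation or oxidative homocoupling of the alkenylboronate may outrun acetate transfer, and traces of water would hydrolyse the enol acetate to the arylacetaldehyde. The fallback sets out from 15 and returns at 20. Wittig reaction with Ph3P=CHOMe (from the phosphonium chloride and KN(SiMe3)2) gives the enol ether 1-(2-methoxyethenyl)-3-prenyl-4-(triisopropylsilyloxy)benzene F5. Mild aqueous acid gives [3-prenyl-4-(triisopropylsilyloxy)phenyl]acetaldehyde F6. O-Acetylation of its enolate (Ac2O, KOAc) gives the enol acetate as an E/Z mixture, from which the conjugated (E)-isomer 20 is separated.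

**Step 3.** The base may remove a proton from the doubly activated ArCH2 of the prenyl group instead of the ring position. The fallback sets out from 6 and returns at 10. Acid methanolysis of both acetals gives 2-prenylresorcinol F7, and magnesium-mediated ortho-formylation (MgCl2, Et3N, paraformaldehyde, MeCN, reflux) installs the aldehyde next to one phenol.

**Step 13.** The C4 cation may lose the C3 proton or accept a hydride from C3 faster than water captures it, which would destroy the C3 centre, or the acid may cleave the C3 silyl ether. The fallback sets out from 26 and returns at 28 without passing through 27. DDQ in CH2Cl2 with pH 7 buffer at 0 °C removes hydride from the methoxy-bearing C4, and the hemiketal formed with water collapses to the ketone. The reaction must be stopped early, because the ArCH2 positions of the prenyl groups are the next most oxidisable sites.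

**Step 6.** O-Alkylation and double C-alkylation compete with the single ortho C-prenylation and keep the conversion low. The fallback sets out from 13 and returns at 14. O-Alkylation with 3-chloro-3-methylbut-1-yne (K2CO3, KI, acetone) gives 4-(2-methylbut-3-yn-2-yloxy)benzaldehyde F8. Semi-hydrogenation over Pd/CaCO3 poisoned with Pb(OAc)2 and quinoline gives 4-(2-methylbut-3-en-2-yloxy)benzaldehyde F9, and aromatic Claisen rearrangement on heating in N,N-diethylaniline delivers the ortho prenyl group.

## Further compounds

F1 | step 10 | 1-[2,4-bis(methoxymethoxy)-3-prenylphenyl]ethanone | COCOc1ccc(C(C)=O)c(OCOC)c1CC=C(C)C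
F2 | step 10 | 4-(methoxymethoxy)-3-prenylbenzaldehyde | COCOc1ccc(C=O)cc1CC=C(C)C
F3 | step 10 | (E)-1-[2,4-bis(methoxymethoxy)-3-prenylphenyl]-3-[4-(methoxymethoxy)-3-prenylphenyl]prop-2-en-1-one | COCOc1ccc(C(=O)/C=C/c2ccc(OCOC)c(CC=C(C)C)c2)c(OCOC)c1CC=C(C)C
F4 | step 10 | (2R,3S)-1-[2,4-bis(methoxymethoxy)-3-prenylphenyl]-2,3-epoxy-3-[4-(methoxymethoxy)-3-prenylphenyl]propan-1-one | COCOc1ccc(C(=O)[C@@H]2O[C@H]2c3ccc(OCOC)c(CC=C(C)C)c3)c(OCOC)c1CC=C(C)C
F5 | step 9 | 1-(2-methoxyethenyl)-3-prenyl-4-(triisopropylsilyloxy)benzene (E/Z mixture) | COC=Cc1ccc(O[Si](C(C)C)(C(C)C)C(C)C)c(CC=C(C)C)c1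
F6 | step 9 | [3-prenyl-4-(triisopropylsilyloxy)phenyl]acetaldehyde | O=CCc1ccc(O[Si](C(C)C)(C(C)C)C(C)C)c(CC=C(C)C)c1
F7 | step 3 | 2-prenylresorcinol | Oc1cccc(O)c1CC=C(C)C
F0 | step 13 | none | none
F8 | step 6 | 4-(2-methylbut-3-yn-2-yloxy)benzaldehyde | C#CC(C)(C)Oc1ccc(C=O)cc1
F9 | step 6 | 4-(2-methylbut-3-en-2-yloxy)benzaldehyde | C=CC(C)(C)Oc1ccc(C=O)cc1
A1 | alternative 1 | 4'-O-triisopropylsilyl-3-hydroxyglabrol | CC(C)=CCc1cc([C@H]2Oc3c(ccc(O)c3CC=C(C)C)C(=O)[C@@H]2O)ccc1O[Si](C(C)C)(C(C)C)C(C)C
A2 | alternative 1 | (8R,9S)-8,9-epoxy-3,5,7-trioxo-4-prenyl-9-[3-prenyl-4-(triisopropylsilyloxy)phenyl]nonanal | CC(C)=CCc1cc([C@@H]2O[C@H]2C(=O)CC(=O)C(CC=C(C)C)C(=O)CC=O)ccc1O[Si](C(C)C)(C(C)C)C(C)C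
A3 | alternative 2 | 7,4'-bis(methoxymethoxy)-8,3'-diprenylflavone | CC(C)=CCc1cc(-c2cc(=O)c3ccc(OCOC)c(CC=C(C)C)c3o2)ccc1OCOC
A4 | alternative 2 | 6-iodo-3-(methoxymethoxy)-2-prenylphenol | Oc1c(I)ccc(OCOC)c1CC=C(C)C
A5 | alternative 2 | 4-ethynyl-1-(methoxymethoxy)-2-prenylbenzene | C#Cc1ccc(OCOC)c(CC=C(C)C)c1
A6 | alternative 3 | (2S)-4-(tert-butyldimethylsilyloxy)-7-(methoxymethoxy)-2-[4-(methoxymethoxy)-3-prenylphenyl]-8-prenyl-2H-chromene | CC(C)=CCc1cc([C@H]2Oc3c(CC=C(C)C)c(OCOC)ccc3C(O[Si](C)(C)C(C)(C)C)=C2)ccc1OCOC
A7 | alternative 3 | (S)-1-[4-(methoxymethoxy)-3-prenylphenyl]prop-2-en-1-yl 6-[1-(tert-butyldimethylsilyloxy)ethenyl]-3-(methoxymethoxy)-2-prenylphenyl ether | CC(C)=CCc1cc([C@H](C=C)Oc2c(CC=C(C)C)c(OCOC)ccc2C(=C)O[Si](C)(C)C(C)(C)C)ccc1OCOC
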